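## Retrosynthetic overview

- Numbering C1–C22 follows the open-chain acid: lactone C=O is C1, ring CH–OH is C3, ring quaternary carbon is C4, side-chain carbinol is C6.
- The only ring (γ-lactone) is closed second to last: target 25 ⇐ O-benzyl lactone 24 ⇐ oxidative lactonisation of triol 21 (C1–OH onto C4–OH).
- C6 ⇐ Sharpless epoxidation of the 2-substituted allylic alcohol 14; C8–C22 come from pentadecyl Grignard 16 at the epoxide CH2; the CH2OH arm becomes the C6 methyl.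
- Key C4–C5 bond ⇐ chelation-controlled Hosomi–Sakurai allylation of α-benzyloxy methyl ketone 6 with allylsilane 11; C3 controls C4.
- 6 ⇐ (S)-α-hydroxy-γ-butyrolactone 1 (C3 from the chiral pool); 11 ⇐ methallyl alcohol 7.

Assumption: reagents and catalysts are named (with SMILES where they add atoms) but not numbered; starting materials 1, 7 and 16 are bought.

## Route

Step 1
Reactants: 1 (3S)-3-hydroxyoxolan-2-one
Product: 2 (3S)-3-(benzyloxy)oxolan-2-one
Conditions: BnOC(=NH)CCl3 (1.3 equiv), TfOH (5 mol %), CH2Cl2/cyclohexane, 0 °C → rt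
Reagents that add atoms: benzyl 2,2,2-trichloroacetimidate, ClC(Cl)(Cl)C(=N)OCc1ccccc1
Why: Acid-catalysed imidate O-benzylation works without base, so the lactone is not opened and the α-stereocentre is not epimerised.

Step 2
Reactants: 2 (3S)-3-(benzyloxy)oxolan-2-one
Product: 3 (2S)-2-(benzyloxy)-4-hydroxy-N-methoxy-N-methylbutanamide
Conditions: MeNH(OMe)·HCl (3 equiv), AlMe3 (3 equiv), CH2Cl2, 0 °C → rt; Rochelle salt work-up; used crude at once
Reagents that add atoms: N,O-dimethylhydroxylamine hydrochloride, CNOC.Cl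
Why: Weinreb aminolysis of the lactone by the aluminium amide opens the ring at the acyl carbon and leaves the stereocentre untouched.

Step 3
Reactants: 3 (2S)-2-(benzyloxy)-4-hydroxy-N-methoxy-N-methylbutanamide
Product: 4 (2S)-2-(benzyloxy)-4-[(tert-butyldiphenylsilyl)oxy]-N-methoxy-N-methylbutanamide
Conditions: TBDPSCl (1.1 equiv), imidazole (2.5 equiv), DMF, 0 °C → rt
Reagents that add atoms: tert-butyl(chloro)diphenylsilane, CC(C)(C)[Si](Cl)(c1ccccc1)c1ccccc1
Why: Standard silylation of the primary alcohol stops relactonisation and gives a C1 protecting group that survives Lewis acid, Grignard and hydride steps.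

Step 4
Reactants: 4 (2S)-2-(benzyloxy)-4-[(tert-butyldiphenylsilyl)oxy]-N-methoxy-N-methylbutanamide
Product: 6 (3S)-3-(benzyloxy)-5-[(tert-butyldiphenylsilyl)oxy]pentan-2-one, via tetrahedral magnesium adduct 5 (not isolated)
Conditions: MeMgBr (1.5 equiv), THF, 0 °C; aq NH4Cl
Reagents that add atoms: methylmagnesium bromide, C[Mg]Br
Why: Weinreb ketone synthesis, in which the chelated adduct holds until work-up so only one methyl is delivered and the α-benzyloxy centre is not disturbed.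

Step 5
Reactants: 7 2-methylprop-2-en-1-ol
Product: 10 2-[(trimethylsilyl)methyl]prop-2-en-1-ol, via dilithio dianion 8 (not isolated), via bis-silyl ether 9 (not isolated)
Conditions: n-BuLi (2.2 equiv), TMEDA, Et2O/THF, 0 °C → rt; Me3SiCl (2.2 equiv), −78 °C → rt; then 1 M H2SO4, THF, rt
Reagents that add atoms: chlorotrimethylsilane, C[Si](C)(C)Cl
Why: Double deprotonation (alkoxide plus allylic methyl) followed by C,O-bis-silylation, and the labile O–SiMe3 is hydrolysed on acidic work-up to leave the allylsilane.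

Step 6
Reactants: 10 2-[(trimethylsilyl)methyl]prop-2-en-1-ol
Product: 11 2-[(trimethylsilyl)methyl]prop-2-en-1-yl acetate
Conditions: Ac2O, pyridine, DMAP (cat.), CH2Cl2, 0 °C → rt
Reagents that add atoms: acetic anhydride, CC(=O)OC(C)=O
Why: Simple acylation masks the hydroxyl so that it cannot bind the Lewis acid in the next step.

Step 7
Reactants: 6 (3S)-3-(benzyloxy)-5-[(tert-butyldiphenylsilyl)oxy]pentan-2-one; 11 2-[(trimethylsilyl)methyl]prop-2-en-1-yl acetate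
Product: 12 (4S,5S)-5-(benzyloxy)-7-[(tert-butyldiphenylsilyl)oxy]-4-hydroxy-4-methyl-2-methylideneheptyl acetate
Conditions: TiCl4 (1.1 equiv), CH2Cl2, −78 °C, 15 min; then 11 (1.5 equiv), −78 °C; aq NaHCO3
Reagents that add atoms: none
Why: Hosomi–Sakurai carbonyl allylation under Cram chelation control, where TiCl4 ties C=O and OBn into a five-membered chelate and the allylsilane attacks the face bearing the α-hydrogen, setting the (4S) tertiary carbinol syn to the C3 oxygen.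

Step 8
Reactants: 12 (4S,5S)-5-(benzyloxy)-7-[(tert-butyldiphenylsilyl)oxy]-4-hydroxy-4-methyl-2-methylideneheptyl acetate
Product: 13 (4S,5S)-5-(benzyloxy)-7-[(tert-butyldiphenylsilyl)oxy]-4-methyl-2-methylidene-4-[(triethylsilyl)oxy]heptyl acetate
Conditions: TESOTf (1.5 equiv), 2,6-lutidine (3 equiv), CH2Cl2, −78 → 0 °C
Reagents that add atoms: triethylsilyl trifluoromethanesulfonate, CC[Si](CC)(CC)OS(=O)(=O)C(F)(F)F
Why: Silyl triflate silylation caps the hindered tertiary hydroxyl, so it can neither bind titanium in the epoxidation nor close a tetrahydrofuran onto the later tosylate.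

Step 9
Reactants: 13 (4S,5S)-5-(benzyloxy)-7-[(tert-butyldiphenylsilyl)oxy]-4-methyl-2-methylidene-4-[(triethylsilyl)oxy]heptyl acetate
Product: 14 (4S,5S)-5-(benzyloxy)-7-[(tert-butyldiphenylsilyl)oxy]-4-methyl-2-methylidene-4-[(triethylsilyl)oxy]heptan-1-ol
Conditions: K2CO3 (0.3 equiv), MeOH, 0 °C
Reagents that add atoms: none
Why: Base-catalysed transesterification removes the acetate while the silyl and benzyl ethers stay in place.

Step 10
Reactants: 14 (4S,5S)-5-(benzyloxy)-7-[(tert-butyldiphenylsilyl)oxy]-4-methyl-2-methylidene-4-[(triethylsilyl)oxy]heptan-1-ol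
Product: 15 {(2R)-2-[(2S,3S)-3-(benzyloxy)-5-[(tert-butyldiphenylsilyl)oxy]-2-methyl-2-[(triethylsilyl)oxy]pentyl]oxiran-2-yl}methanol
Conditions: Ti(OiPr)4 (10 mol %), D-(−)-diisopropyl tartrate (12 mol %), t-BuOOH (2 equiv), 4 Å MS, CH2Cl2, −20 °C
Reagents that add atoms: tert-butyl hydroperoxide, CC(C)(C)OO
Why: Sharpless–Katsuki asymmetric epoxidation under reagent control, in which D-(−)-tartrate gives the (R)-epoxy alcohol (L-(+)-tartrate gives the (S) series, as in (S)-2-methylglycidol from methallyl alcohol) and thereby fixes C6.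

Step 11
Reactants: 15 {(2R)-2-[(2S,3S)-3-(benzyloxy)-5-[(tert-butyldiphenylsilyl)oxy]-2-methyl-2-[(triethylsilyl)oxy]pentyl]oxiran-2-yl}methanol; 16 pentadecylmagnesium bromide
Product: 17 (3S,4S,6R)-3-(benzyloxy)-1-[(tert-butyldiphenylsilyl)oxy]-6-(hydroxymethyl)-4-methyl-4-[(triethylsilyl)oxy]docosan-6-ol
Conditions: 16 (3.5 equiv, commercial Et2O solution), CuI (20 mol %), THF, −30 → 0 °C; aq NH4Cl
Reagents that add atoms: none
Why: Copper-catalysed Grignard SN2 opening at the unsubstituted epoxide CH2 builds the C16 chain without touching the quaternary C6–O bond, so C6 keeps its configuration.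

Step 12
Reactants: 17 (3S,4S,6R)-3-(benzyloxy)-1-[(tert-butyldiphenylsilyl)oxy]-6-(hydroxymethyl)-4-methyl-4-[(triethylsilyl)oxy]docosan-6-ol
Product: 18 [(2R)-2-{(2S,3S)-3-(benzyloxy)-5-[(tert-butyldiphenylsilyl)oxy]-2-methyl-2-[(triethylsilyl)oxy]pentyl}-2-hydroxyoctadecyl] 4-methylbenzenesulfonate
Conditions: TsCl (1.3 equiv), Et3N (2.5 equiv), DMAP (cat.), CH2Cl2, 0 °C → rt
Reagents that add atoms: 4-methylbenzenesulfonyl chloride, Cc1ccc(cc1)S(Cl)(=O)=O
Why: Sulfonylation is selective for the primary hydroxyl because the only other free hydroxyl is tertiary.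

Step 13
Reactants: 18 [(2R)-2-{(2S,3S)-3-(benzyloxy)-5-[(tert-butyldiphenylsilyl)oxy]-2-methyl-2-[(triethylsilyl)oxy]pentyl}-2-hydroxyoctadecyl] 4-methylbenzenesulfonate
Product: 20 (3S,4S,6R)-3-(benzyloxy)-1-[(tert-butyldiphenylsilyl)oxy]-4,6-dimethyl-4-[(triethylsilyl)oxy]docosan-6-ol, via epoxide 19 (not isolated)
Conditions: LiEt3BH (4 equiv), THF, 0 °C → rt; H2O
Reagents that add atoms: none
Why: The C6 alkoxide displaces the neighbouring tosylate (intramolecular Williamson) and Super-Hydride opens the terminal epoxide at CH2, so the CH2OH arm becomes the C6 methyl with the C6–O bond intact.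

Step 14
Reactants: 20 (3S,4S,6R)-3-(benzyloxy)-1-[(tert-butyldiphenylsilyl)oxy]-4,6-dimethyl-4-[(triethylsilyl)oxy]docosan-6-ol
Product: 21 (3S,4S,6R)-3-(benzyloxy)-4,6-dimethyldocosane-1,4,6-triol
Conditions: TBAF (4 equiv), THF, rt → 45 °C
Reagents that add atoms: none
Why: Fluoride-mediated desilylation removes the primary TBDPS and the tertiary TES ether in one operation.

Step 15
Reactants: 21 (3S,4S,6R)-3-(benzyloxy)-4,6-dimethyldocosane-1,4,6-triol
Product: 24 (4S,5S)-4-(benzyloxy)-5-[(2R)-2-hydroxy-2-methyloctadecyl]-5-methyloxolan-2-one, via hydroxy aldehyde 22 (not isolated), via lactol 23 (not isolated)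
Conditions: TEMPO (20 mol %), PhI(OAc)2 (2.5 equiv), CH2Cl2, rt
Reagents that add atoms: none
Why: TEMPO/BAIB oxidative lactonisation oxidises only the primary alcohol, the aldehyde is trapped by the C4 hydroxyl as a five-membered lactol, and this is oxidised on to the γ-lactone.

Step 16
Reactants: 24 (4S,5S)-4-(benzyloxy)-5-[(2R)-2-hydroxy-2-methyloctadecyl]-5-methyloxolan-2-one
Product: 25 (4S,5S)-4-hydroxy-5-[(2R)-2-hydroxy-2-methyloctadecyl]-5-methyloxolan-2-one
Conditions: H2 (1 atm), 10 % Pd/C, EtOAc, rt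
Reagents that add atoms: none
Why: Neutral hydrogenolysis of the benzyl ether spares the lactone and the tertiary alcohols and avoids base-induced β-elimination to the butenolide.

## Compound list

1 | (3S)-3-hydroxyoxolan-2-one | O=C1OCC[C@@H]1O | starting material
2 | (3S)-3-(benzyloxy)oxolan-2-one | O=C1OCC[C@@H]1OCc1ccccc1 | intermediate
3 | (2S)-2-(benzyloxy)-4-hydroxy-N-methoxy-N-methylbutanamide | CON(C)C(=O)[C@@H](OCc1ccccc1)CCO | intermediate
4 | (2S)-2-(benzyloxy)-4-[(tert-butyldiphenylsilyl)oxy]-N-methoxy-N-methylbutanamide | CON(C)C(=O)[C@@H](OCc1ccccc1)CCO[Si](c1ccccc1)(c1ccccc1)C(C)(C)C | intermediate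
5 | bromomagnesium (3S)-3-(benzyloxy)-5-[(tert-butyldiphenylsilyl)oxy]-2-[methoxy(methyl)amino]pentan-2-olate | CON(C)C(C)(O[Mg]Br)[C@@H](OCc1ccccc1)CCO[Si](c1ccccc1)(c1ccccc1)C(C)(C)C | intermediate
6 | (3S)-3-(benzyloxy)-5-[(tert-butyldiphenylsilyl)oxy]pentan-2-one | CC(=O)[C@@H](OCc1ccccc1)CCO[Si](c1ccccc1)(c1ccccc1)C(C)(C)C | intermediate
7 | 2-methylprop-2-en-1-ol | CC(=C)CO | starting material
8 | lithium 2-(lithiomethyl)prop-2-en-1-olate | [Li]CC(=C)CO[Li] | intermediate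
9 | trimethyl({2-[(trimethylsilyl)methyl]prop-2-en-1-yl}oxy)silane | C[Si](C)(C)CC(=C)CO[Si](C)(C)C | intermediate
10 | 2-[(trimethylsilyl)methyl]prop-2-en-1-ol | C[Si](C)(C)CC(=C)CO | intermediate
11 | 2-[(trimethylsilyl)methyl]prop-2-en-1-yl acetate | CC(=O)OCC(=C)C[Si](C)(C)C | intermediate
12 | (4S,5S)-5-(benzyloxy)-7-[(tert-butyldiphenylsilyl)oxy]-4-hydroxy-4-methyl-2-methylideneheptyl acetate | CC(=O)OCC(=C)C[C@](C)(O)[C@@H](OCc1ccccc1)CCO[Si](c1ccccc1)(c1ccccc1)C(C)(C)C | intermediate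
13 | (4S,5S)-5-(benzyloxy)-7-[(tert-butyldiphenylsilyl)oxy]-4-methyl-2-methylidene-4-[(triethylsilyl)oxy]heptyl acetate | CC(=O)OCC(=C)C[C@](C)(O[Si](CC)(CC)CC)[C@@H](OCc1ccccc1)CCO[Si](c1ccccc1)(c1ccccc1)C(C)(C)C | intermediate
14 | (4S,5S)-5-(benzyloxy)-7-[(tert-butyldiphenylsilyl)oxy]-4-methyl-2-methylidene-4-[(triethylsilyl)oxy]heptan-1-ol | OCC(=C)C[C@](C)(O[Si](CC)(CC)CC)[C@@H](OCc1ccccc1)CCO[Si](c1ccccc1)(c1ccccc1)C(C)(C)C | intermediate
15 | {(2R)-2-[(2S,3S)-3-(benzyloxy)-5-[(tert-butyldiphenylsilyl)oxy]-2-methyl-2-[(triethylsilyl)oxy]pentyl]oxiran-2-yl}methanol | OC[C@@]1(CO1)C[C@](C)(O[Si](CC)(CC)CC)[C@@H](OCc1ccccc1)CCO[Si](c1ccccc1)(c1ccccc1)C(C)(C)C | intermediate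
16 | pentadecylmagnesium bromide | CCCCCCCCCCCCCCC[Mg]Br | starting material
17 | (3S,4S,6R)-3-(benzyloxy)-1-[(tert-butyldiphenylsilyl)oxy]-6-(hydroxymethyl)-4-methyl-4-[(triethylsilyl)oxy]docosan-6-ol | CCCCCCCCCCCCCCCC[C@@](CO)(O)C[C@](C)(O[Si](CC)(CC)CC)[C@@H](OCc1ccccc1)CCO[Si](c1ccccc1)(c1ccccc1)C(C)(C)C | intermediate
18 | [(2R)-2-{(2S,3S)-3-(benzyloxy)-5-[(tert-butyldiphenylsilyl)oxy]-2-methyl-2-[(triethylsilyl)oxy]pentyl}-2-hydroxyoctadecyl] 4-methylbenzenesulfonate | CCCCCCCCCCCCCCCC[C@@](COS(=O)(=O)c1ccc(C)cc1)(O)C[C@](C)(O[Si](CC)(CC)CC)[C@@H](OCc1ccccc1)CCO[Si](c1ccccc1)(c1ccccc1)C(C)(C)C | intermediate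
19 | (2R)-2-{(2S,3S)-3-(benzyloxy)-5-[(tert-butyldiphenylsilyl)oxy]-2-methyl-2-[(triethylsilyl)oxy]pentyl}-2-hexadecyloxirane | CCCCCCCCCCCCCCCC[C@]1(CO1)C[C@](C)(O[Si](CC)(CC)CC)[C@@H](OCc1ccccc1)CCO[Si](c1ccccc1)(c1ccccc1)C(C)(C)C | intermediate
20 | (3S,4S,6R)-3-(benzyloxy)-1-[(tert-butyldiphenylsilyl)oxy]-4,6-dimethyl-4-[(triethylsilyl)oxy]docosan-6-ol | CCCCCCCCCCCCCCCC[C@@](C)(O)C[C@](C)(O[Si](CC)(CC)CC)[C@@H](OCc1ccccc1)CCO[Si](c1ccccc1)(c1ccccc1)C(C)(C)C | intermediate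
21 | (3S,4S,6R)-3-(benzyloxy)-4,6-dimethyldocosane-1,4,6-triol | CCCCCCCCCCCCCCCC[C@@](C)(O)C[C@](C)(O)[C@@H](OCc1ccccc1)CCO | intermediate
22 | (3S,4S,6R)-3-(benzyloxy)-4,6-dihydroxy-4,6-dimethyldocosanal | CCCCCCCCCCCCCCCC[C@@](C)(O)C[C@](C)(O)[C@@H](OCc1ccccc1)CC=O | intermediate
23 | (4S,5S)-4-(benzyloxy)-5-[(2R)-2-hydroxy-2-methyloctadecyl]-5-methyloxolan-2-ol | CCCCCCCCCCCCCCCC[C@@](C)(O)C[C@]1(C)OC(O)C[C@@H]1OCc1ccccc1 | intermediate
24 | (4S,5S)-4-(benzyloxy)-5-[(2R)-2-hydroxy-2-methyloctadecyl]-5-methyloxolan-2-one | CCCCCCCCCCCCCCCC[C@@](C)(O)C[C@]1(C)OC(=O)C[C@@H]1OCc1ccccc1 | intermediate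
25 | (4S,5S)-4-hydroxy-5-[(2R)-2-hydroxy-2-methyloctadecyl]-5-methyloxolan-2-one | CCCCCCCCCCCCCCCC[C@@](C)(O)C[C@]1(C)OC(=O)C[C@@H]1O | target

## Summary

Total step count: 16.
Longest linear sequence: 14 steps (steps 1–4 and 7–16, from 1 to 25).

Three steps most likely to fail:

**Step 7 (key allylation).** The acetoxymethyl-substituted allylsilane is a weaker nucleophile than allyl-SiMe3, the electrophile is a ketone, and any non-chelated pathway erodes the C4 selectivity. The fallback sets out from 6 and comes back at 12. Ketone 6 is allylated in a zinc Barbier reaction with ethyl 2-(bromomethyl)acrylate (activated Zn, THF, zinc chelated between C=O and OBn). This gives ethyl (4S,5S)-5-(benzyloxy)-7-[(tert-butyldiphenylsilyl)oxy]-4-hydroxy-4-methyl-2-methylideneheptanoate F1, which lactonises in the flask to (5S)-5-[(1S)-1-(benzyloxy)-3-[(tert-butyldiphenylsilyl)oxy]propyl]-5-methyl-3-methylideneoxolan-2-one F2. DIBAL-H (CH2Cl2, −78 → 0 °C) reduces the lactone to (4S,5S)-5-(benzyloxy)-7-[(tert-butyldiphenylsilyl)oxy]-4-methyl-2-methylideneheptane-1,4-diol F3. Acetylation of the primary allylic hydroxyl alone (Ac2O, pyridine, 0 °C) returns to 12.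

**Step 10 (asymmetric epoxidation).** A 2-substituted allylic alcohol with a bulky neighbour may give lower selectivity, and the 2,2-disubstituted epoxy alcohol is sensitive to titanium-promoted opening. The fallback sets out from 14 and comes back at 20, and it makes both C6 epimers useful. Alcohol 14 is epoxidised without chiral control (VO(acac)2, t-BuOOH, CH2Cl2) to a mixture of 15 and its epimer {(2S)-2-[(2S,3S)-3-(benzyloxy)-5-[(tert-butyldiphenylsilyl)oxy]-2-methyl-2-[(triethylsilyl)oxy]pentyl]oxiran-2-yl}methanol F4. These are diastereomers and are separated by chromatography; 15 continues through steps 11–13. In the epimer the two arms of C6 are used the other way round. LiEt3BH opens the epoxide at CH2 to (2S,4S,5S)-5-(benzyloxy)-7-[(tert-butyldiphenylsilyl)oxy]-2,4-dimethyl-4-[(triethylsilyl)oxy]heptane-1,2-diol F5. TsCl/Et3N/DMAP gives (2S,4S,5S)-5-(benzyloxy)-7-[(tert-butyldiphenylsilyl)oxy]-2-hydroxy-2,4-dimethyl-4-[(triethylsilyl)oxy]heptyl 4-methylbenzenesulfonate F6. K2CO3/MeOH closes (2S)-2-[(2S,3S)-3-(benzyloxy)-5-[(tert-butyldiphenylsilyl)oxy]-2-methyl-2-[(triethylsilyl)oxy]pentyl]-2-methyloxirane F7. Opening F7 at CH2 with 16 and CuI (cat.) gives the same (6R) carbinol 20.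

**Step 11 (cuprate opening).** A long-chain Grignard on a free, hindered epoxy alcohol can stall or give bromohydrin through MgBr2. The fallback sets out from 15 and comes back at 17. Diethyl(pentadec-1-yn-1-yl)aluminium (from pentadec-1-yne, n-BuLi and Et2AlCl; toluene, 0 °C) is delivered through the aluminium alkoxide of 15 and opens the epoxide at CH2. This gives (3S,4S,6R)-3-(benzyloxy)-1-[(tert-butyldiphenylsilyl)oxy]-6-(hydroxymethyl)-4-methyl-4-[(triethylsilyl)oxy]docos-8-yn-6-ol F8. Hydrogenation over PtO2 (H2 1 atm, EtOAc), which leaves the benzyl ether alone, saturates the triple bond and gives 17.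

## Further compounds

F1 | step 7 | ethyl (4S,5S)-5-(benzyloxy)-7-[(tert-butyldiphenylsilyl)oxy]-4-hydroxy-4-methyl-2-methylideneheptanoate | CCOC(=O)C(=C)C[C@](C)(O)[C@@H](OCc1ccccc1)CCO[Si](c1ccccc1)(c1ccccc1)C(C)(C)C
F2 | step 7 | (5S)-5-[(1S)-1-(benzyloxy)-3-[(tert-butyldiphenylsilyl)oxy]propyl]-5-methyl-3-methylideneoxolan-2-one | C=C1C[C@](C)(OC1=O)[C@@H](OCc1ccccc1)CCO[Si](c1ccccc1)(c1ccccc1)C(C)(C)C
F3 | step 7 | (4S,5S)-5-(benzyloxy)-7-[(tert-butyldiphenylsilyl)oxy]-4-methyl-2-methylideneheptane-1,4-diol | OCC(=C)C[C@](C)(O)[C@@H](OCc1ccccc1)CCO[Si](c1ccccc1)(c1ccccc1)C(C)(C)C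
F4 | step 10 | {(2S)-2-[(2S,3S)-3-(benzyloxy)-5-[(tert-butyldiphenylsilyl)oxy]-2-methyl-2-[(triethylsilyl)oxy]pentyl]oxiran-2-yl}methanol | OC[C@]1(CO1)C[C@](C)(O[Si](CC)(CC)CC)[C@@H](OCc1ccccc1)CCO[Si](c1ccccc1)(c1ccccc1)C(C)(C)C
F5 | step 10 | (2S,4S,5S)-5-(benzyloxy)-7-[(tert-butyldiphenylsilyl)oxy]-2,4-dimethyl-4-[(triethylsilyl)oxy]heptane-1,2-diol | OC[C@](O)(C)C[C@](C)(O[Si](CC)(CC)CC)[C@@H](OCc1ccccc1)CCO[Si](c1ccccc1)(c1ccccc1)C(C)(C)C
F6 | step 10 | (2S,4S,5S)-5-(benzyloxy)-7-[(tert-butyldiphenylsilyl)oxy]-2-hydroxy-2,4-dimethyl-4-[(triethylsilyl)oxy]heptyl 4-methylbenzenesulfonate | Cc1ccc(cc1)S(=O)(=O)OC[C@](O)(C)C[C@](C)(O[Si](CC)(CC)CC)[C@@H](OCc1ccccc1)CCO[Si](c1ccccc1)(c1ccccc1)C(C)(C)C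
F7 | step 10 | (2S)-2-[(2S,3S)-3-(benzyloxy)-5-[(tert-butyldiphenylsilyl)oxy]-2-methyl-2-[(triethylsilyl)oxy]pentyl]-2-methyloxirane | C[C@@]1(CO1)C[C@](C)(O[Si](CC)(CC)CC)[C@@H](OCc1ccccc1)CCO[Si](c1ccccc1)(c1ccccc1)C(C)(C)C
F8 | step 11 | (3S,4S,6R)-3-(benzyloxy)-1-[(tert-butyldiphenylsilyl)oxy]-6-(hydroxymethyl)-4-methyl-4-[(triethylsilyl)oxy]docos-8-yn-6-ol | CCCCCCCCCCCCCC#CC[C@@](CO)(O)C[C@](C)(O[Si](CC)(CC)CC)[C@@H](OCc1ccccc1)CCO[Si](c1ccccc1)(c1ccccc1)C(C)(C)C
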